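**Strategy.** Ring C is grown onto ring B instead of being coupled as a preformed arene. Ring C bears its two carbon substituents, the bond to ring B at C1 and the phenethyl chain at C6, side by side, and its two hydroxyls at C3 and C4 on the far edge. The four carbons C2, C1, C6 and C5 can therefore come from a butadiene substituted at both inner positions, and C3–C4 from an alkene carrying two cis oxygens. A single Diels–Alder reaction of vinylene carbonate with a diene that holds dibenzyl-protected ring B on one inner carbon and the phenethyl chain on the other forms C2–C3 and C4–C5 and closes ring C; carbonate cleavage and double oxidation then aromatise it.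

Key step: step 8

Remark: rings A and D are the two 3-methoxyphenyl groups, ring B is the catechol ring that stems from 5-bromovanillin, and ring C is the ring made in the key step. The cycloadduct and the diol derived from it are racemic (one enantiomer drawn), and their stereocentres vanish on aromatisation. Diethyl (3-methoxybenzyl)phosphonate and 3-methoxybenzyl bromide are taken as catalogue compounds.

**Step 1**
Reactants: 1 5-bromovanillin
Product: 2 3-bromo-4,5-dihydroxybenzaldehyde
Conditions: AlCl3, pyridine, CH2Cl2, reflux; then aq. HCl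
Reagents that add atoms: none
Why: Lewis acid-assisted nucleophilic demethylation, in which AlCl3 chelates the ortho-hydroxy methoxy pair and pyridine removes the activated methyl group, a standard cleavage of guaiacol-type ethers that leaves the aldehyde and the aryl bromide untouched.

**Step 2**
Reactants: 2 3-bromo-4,5-dihydroxybenzaldehyde
Product: 3 3,4-bis(benzyloxy)-5-bromobenzaldehyde
Conditions: BnBr, K2CO3, DMF, 60 °C
Reagents that add atoms: benzyl bromide, BrCc1ccccc1
Why: Williamson ether synthesis on both phenoxides installs benzyl ethers that should survive every later step and are removed by hydrogenolysis at the end.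

**Step 3**
Reactants: 3 3,4-bis(benzyloxy)-5-bromobenzaldehyde; 4 diethyl (3-methoxybenzyl)phosphonate
Product: 6 (E)-1,2-bis(benzyloxy)-3-bromo-5-[2-(3-methoxyphenyl)ethenyl]benzene, via potassium phosphonate carbanion 5 (not isolated)
Conditions: t-BuOK, THF, 0 °C to rt
Reagents that add atoms: none
Why: Horner–Wadsworth–Emmons olefination of the non-enolisable aldehyde with the benzylic phosphonate carbanion should give the E-stilbene under the usual thermodynamic control, and the alkene geometry is erased again in step 4.

**Step 4**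
Reactants: 6 (E)-1,2-bis(benzyloxy)-3-bromo-5-[2-(3-methoxyphenyl)ethenyl]benzene
Product: 7 1,2-bis(benzyloxy)-3-bromo-5-[2-(3-methoxyphenyl)ethyl]benzene
Conditions: TsNHNH2, NaOAc, DME/H2O, reflux
Reagents that add atoms: none
Why: Diimide reduction, in which diimide released from the sulfonyl hydrazide transfers two hydrogens concertedly to the stilbene C=C bond and, unlike hydrogenation over palladium, spares the aryl bromide and the benzyl ethers.

**Step 5**
Reactants: 8 1-(trimethylsilyl)propyne; 9 3-methoxybenzyl bromide
Product: 12 4-(3-methoxyphenyl)but-1-yne, via lithiated 1-(trimethylsilyl)propyne 10 (not isolated), via silyl-capped alkyne 11 (not isolated)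
Conditions: n-BuLi, THF, −78 °C; 9, −78 °C to rt; then MeOH, K2CO3, rt
Reagents that add atoms: none
Why: Propargylic lithiation of the silyl-blocked propyne followed by SN2 alkylation at CH2 with the benzylic bromide builds the four-carbon chain, and methoxide-mediated protodesilylation in the same flask frees the terminal alkyne.

**Step 6**
Reactants: 7 1,2-bis(benzyloxy)-3-bromo-5-[2-(3-methoxyphenyl)ethyl]benzene; 12 4-(3-methoxyphenyl)but-1-yne
Product: 13 1,2-bis(benzyloxy)-5-[2-(3-methoxyphenyl)ethyl]-3-[4-(3-methoxyphenyl)but-1-yn-1-yl]benzene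
Conditions: PdCl2(MeCN)2 (cat.), XPhos, Cs2CO3, MeCN, 80 °C
Reagents that add atoms: none
Why: Copper-free Sonogashira coupling, in which the bulky electron-rich biarylphosphine promotes oxidative addition of the electron-rich ortho-alkoxy aryl bromide to zerovalent palladium and the absence of copper suppresses alkyne homocoupling.

**Step 7**
Reactants: 13 1,2-bis(benzyloxy)-5-[2-(3-methoxyphenyl)ethyl]-3-[4-(3-methoxyphenyl)but-1-yn-1-yl]benzene; 14 ethylene
Product: 15 2-{2,3-bis(benzyloxy)-5-[2-(3-methoxyphenyl)ethyl]phenyl}-3-[2-(3-methoxyphenyl)ethyl]buta-1,3-diene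
Conditions: second-generation Grubbs catalyst RuCl2(=CHPh)(H2IMes)(PCy3) (10 mol%), ethylene (1 atm), toluene, 80 °C
Reagents that add atoms: none
Why: Cross enyne metathesis with ethylene, in which the ruthenium methylidene adds across the alkyne to a vinylcarbene that ethylene releases as the 2,3-disubstituted butadiene, a transformation established for aryl alkyl internal alkynes with this catalyst.

**Step 8**
Reactants: 15 2-{2,3-bis(benzyloxy)-5-[2-(3-methoxyphenyl)ethyl]phenyl}-3-[2-(3-methoxyphenyl)ethyl]buta-1,3-diene; 16 vinylene carbonate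
Product: 17 cis-5-{2,3-bis(benzyloxy)-5-[2-(3-methoxyphenyl)ethyl]phenyl}-6-[2-(3-methoxyphenyl)ethyl]-3a,4,7,7a-tetrahydro-1,3-benzodioxol-2-one (racemic, 3aS*,7aR*)
Conditions: 16 (10 equiv), BHT (cat.), o-xylene, sealed tube, 175 °C
Reagents that add atoms: none
Why: Thermal Diels–Alder reaction, in which the s-cis conformer of diene 15 and the alkene of 16 combine in a concerted suprafacial (4+2) cycloaddition, the reaction type known for vinylene carbonate with 2,3-dimethylbutadiene and other 2,3-disubstituted butadienes at about this temperature. Ring C closes by intermolecular (4+2) annulation: the two diene CH2 termini bond to the two carbons of 16 to make C2–C3 and C4–C5, so ring B and the phenethyl chain end up on the adjacent alkene carbons C1 and C6. The two new stereocentres at C3 and C4 are set cis by the Z geometry locked into the cyclic dienophile, which suprafacial addition preserves; the diene is achiral, so 17 should form as a racemate, which is harmless because both centres become sp2 in step 10. No regiochemical question arises because the dienophile is symmetric. The selectivity the step needs is cross-cycloaddition ahead of dimerisation or polymerisation of the 2-aryldiene, which the large excess of 16 and the radical inhibitor should secure, while substitution at both inner diene carbons favours the reactive s-cis conformer. Benzyl and methyl ethers are inert at this temperature.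

**Step 9**
Reactants: 17 cis-fused cyclohexene carbonate
Product: 18 cis-4-{2,3-bis(benzyloxy)-5-[2-(3-methoxyphenyl)ethyl]phenyl}-5-[2-(3-methoxyphenyl)ethyl]cyclohex-4-ene-1,2-diol (racemic, 1R*,2S*)
Conditions: K2CO3 (cat.), MeOH/THF, rt
Reagents that add atoms: none
Why: Base-catalysed transesterification of the cyclic carbonate with methanol releases the diol without touching either C–O bond, so the cis configuration is retained.

**Step 10**
Reactants: 18 cis-cyclohex-4-ene-1,2-diol
Product: 20 2',3'-bis(benzyloxy)-5',6-bis[2-(3-methoxyphenyl)ethyl]-[1,1'-biphenyl]-3,4-diol, via cyclohex-4-ene-1,2-dione 19 (not isolated)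
Conditions: (COCl)2, DMSO, CH2Cl2, −78 °C; then Et3N, −78 °C to rt
Reagents that add atoms: none
Why: Double Swern oxidation converts both secondary alcohols into ketones, and the resulting cyclohex-4-ene-1,2-dione is the keto tautomer of a catechol, so two amine-assisted enolisations driven by aromatisation should deliver ring C as the arene, as established for diols derived from vinylene carbonate cycloadducts.

**Step 11**
Reactants: 20 2',3'-bis(benzyloxy)-5',6-bis[2-(3-methoxyphenyl)ethyl]-[1,1'-biphenyl]-3,4-diol
Product: 21 isoplagilin, 5,6'-bis[2-(3-methoxyphenyl)ethyl]-[1,1'-biphenyl]-2,3,3',4'-tetrol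
Conditions: H2 (1 atm), 10% Pd/C, EtOAc/MeOH, rt
Reagents that add atoms: none
Why: Catalytic hydrogenolysis of the two benzyl aryl ethers frees the ring B catechol, while the methyl ethers, the biaryl bond and the saturated two-carbon chains are inert.

**Compound list**

1 | 5-bromovanillin (3-bromo-4-hydroxy-5-methoxybenzaldehyde) | COc1cc(C=O)cc(Br)c1O | starting material
2 | 3-bromo-4,5-dihydroxybenzaldehyde | O=Cc1cc(O)c(O)c(Br)c1 | intermediate
3 | 3,4-bis(benzyloxy)-5-bromobenzaldehyde | O=Cc1cc(OCc2ccccc2)c(OCc2ccccc2)c(Br)c1 | intermediate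
4 | diethyl (3-methoxybenzyl)phosphonate | CCOP(=O)(Cc1cccc(OC)c1)OCC | starting material
5 | potassium salt of the benzylic carbanion of 4 | CCOP(=O)([CH-]c1cccc(OC)c1)OCC.[K+] | intermediate (not isolated)
6 | (E)-1,2-bis(benzyloxy)-3-bromo-5-[2-(3-methoxyphenyl)ethenyl]benzene | COc1cccc(/C=C/c2cc(OCc3ccccc3)c(OCc3ccccc3)c(Br)c2)c1 | intermediate
7 | 1,2-bis(benzyloxy)-3-bromo-5-[2-(3-methoxyphenyl)ethyl]benzene | COc1cccc(CCc2cc(OCc3ccccc3)c(OCc3ccccc3)c(Br)c2)c1 | intermediate
8 | 1-(trimethylsilyl)propyne | CC#C[Si](C)(C)C | starting material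
9 | 3-methoxybenzyl bromide | COc1cccc(CBr)c1 | starting material
10 | [3-(trimethylsilyl)prop-2-yn-1-yl]lithium | [Li]CC#C[Si](C)(C)C | intermediate (not isolated)
11 | [4-(3-methoxyphenyl)but-1-yn-1-yl]trimethylsilane | COc1cccc(CCC#C[Si](C)(C)C)c1 | intermediate (not isolated)
12 | 4-(3-methoxyphenyl)but-1-yne | COc1cccc(CCC#C)c1 | intermediate
13 | 1,2-bis(benzyloxy)-5-[2-(3-methoxyphenyl)ethyl]-3-[4-(3-methoxyphenyl)but-1-yn-1-yl]benzene | COc1cccc(CCC#Cc2cc(CCc3cccc(OC)c3)cc(OCc3ccccc3)c2OCc2ccccc2)c1 | intermediate
14 | ethylene | C=C | starting material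
15 | 2-{2,3-bis(benzyloxy)-5-[2-(3-methoxyphenyl)ethyl]phenyl}-3-[2-(3-methoxyphenyl)ethyl]buta-1,3-diene | COc1cccc(CCc2cc(OCc3ccccc3)c(OCc3ccccc3)c(C(=C)C(=C)CCc3cccc(OC)c3)c2)c1 | intermediate
16 | vinylene carbonate (1,3-dioxol-2-one) | O=C1OC=CO1 | starting material
17 | cis-5-{2,3-bis(benzyloxy)-5-[2-(3-methoxyphenyl)ethyl]phenyl}-6-[2-(3-methoxyphenyl)ethyl]-3a,4,7,7a-tetrahydro-1,3-benzodioxol-2-one, racemic, one enantiomer drawn | O=C1O[C@H]2CC(c3cc(CCc4cccc(OC)c4)cc(OCc4ccccc4)c3OCc3ccccc3)=C(CCc3cccc(OC)c3)C[C@H]2O1 | intermediate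
18 | cis-4-{2,3-bis(benzyloxy)-5-[2-(3-methoxyphenyl)ethyl]phenyl}-5-[2-(3-methoxyphenyl)ethyl]cyclohex-4-ene-1,2-diol, racemic, one enantiomer drawn | O[C@H]1CC(c2cc(CCc3cccc(OC)c3)cc(OCc3ccccc3)c2OCc2ccccc2)=C(CCc2cccc(OC)c2)C[C@H]1O | intermediate
19 | 4-{2,3-bis(benzyloxy)-5-[2-(3-methoxyphenyl)ethyl]phenyl}-5-[2-(3-methoxyphenyl)ethyl]cyclohex-4-ene-1,2-dione | O=C1CC(c2cc(CCc3cccc(OC)c3)cc(OCc3ccccc3)c2OCc2ccccc2)=C(CCc2cccc(OC)c2)CC1=O | intermediate (not isolated)
20 | 2',3'-bis(benzyloxy)-5',6-bis[2-(3-methoxyphenyl)ethyl]-[1,1'-biphenyl]-3,4-diol | Oc1cc(CCc2cccc(OC)c2)c(-c2cc(CCc3cccc(OC)c3)cc(OCc3ccccc3)c2OCc2ccccc2)cc1O | intermediate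
21 | isoplagilin, 5,6'-bis[2-(3-methoxyphenyl)ethyl]-[1,1'-biphenyl]-2,3,3',4'-tetrol | COc1cccc(CCc2cc(O)c(O)c(-c3cc(O)c(O)cc3CCc3cccc(OC)c3)c2)c1 | target

**Step count.** Total: 11 steps. Longest linear sequence: 10 steps (steps 1–4 and 6–11); step 5 is the side branch.

**Steps most likely to fail**

Step 8. The cycloaddition to a weakly activated dienophile is slow, so thermal dimerisation or radical polymerisation of the 2-aryldiene may outrun it. The fallback gives up the cycloaddition and brings ring C in as a preformed arene, setting out from bromide 7. Borylation of 7 (B2pin2, PdCl2(dppf), KOAc, dioxane, 90 °C) would give the pinacol boronate F1. Commercial 3,4-bis(benzyloxy)benzaldehyde would be brominated para to the 3-benzyloxy group (Br2, AcOH, rt) to 2-bromo-4,5-bis(benzyloxy)benzaldehyde F2. Olefination of F2 with phosphonate 4 under the conditions of step 3 would give the bromostilbene F3. Suzuki–Miyaura coupling of F1 with F3 (Pd(OAc)2, SPhos, K3PO4, toluene/H2O, 90 °C) would give the tetrabenzyl biaryl stilbene F4. Hydrogenation over Pd/C as in step 11 would then saturate the stilbene and cleave all four benzyl ethers in one operation, rejoining the route at target 21.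

Step 7. The catalytic cycle may stall, either because the ortho-benzyloxy oxygen chelates the ruthenium vinylcarbene or because the methylidene adds only slowly to the hindered internal alkyne. The fallback sets out from alkyne 13 and avoids metathesis. Oxidation of the triple bond (PdCl2 cat., DMSO, 120–140 °C) would give the 1,2-diketone F5. Double carbonyl methylenation with Cp2TiMe2 (toluene, 70 °C), a reagent that tolerates enolisable ketones, would return to the route at diene 15.

Step 10. The second oxidation may stop at the α-hydroxy ketone, or surplus activated DMSO may methylthiomethylate the newly formed catechol. The fallback sets out from diol 18 and uses hypervalent iodine with deliberate over-oxidation. Excess 2-iodoxybenzoic acid (DMSO, rt), which takes 1,2-diols to 1,2-diketones without C–C cleavage and catechols on to quinones, would carry the material through to the ortho-quinone F6. Reduction with aqueous Na2S2O4 would then return to the route at catechol 20.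

**Further compounds**

F1 | step 8 | 2-{2,3-bis(benzyloxy)-5-[2-(3-methoxyphenyl)ethyl]phenyl}-4,4,5,5-tetramethyl-1,3,2-dioxaborolane | COc1cccc(CCc2cc(OCc3ccccc3)c(OCc3ccccc3)c(B3OC(C)(C)C(C)(C)O3)c2)c1
F2 | step 8 | 2-bromo-4,5-bis(benzyloxy)benzaldehyde | O=Cc1cc(OCc2ccccc2)c(OCc2ccccc2)cc1Br
F3 | step 8 | (E)-1,2-bis(benzyloxy)-4-bromo-5-[2-(3-methoxyphenyl)ethenyl]benzene | COc1cccc(/C=C/c2cc(OCc3ccccc3)c(OCc3ccccc3)cc2Br)c1
F4 | step 8 | 2,3,4',5'-tetrakis(benzyloxy)-2'-[(E)-2-(3-methoxyphenyl)ethenyl]-5-[2-(3-methoxyphenyl)ethyl]-1,1'-biphenyl | COc1cccc(/C=C/c2cc(OCc3ccccc3)c(OCc3ccccc3)cc2-c2cc(CCc3cccc(OC)c3)cc(OCc3ccccc3)c2OCc2ccccc2)c1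
F5 | step 7 | 1-{2,3-bis(benzyloxy)-5-[2-(3-methoxyphenyl)ethyl]phenyl}-4-(3-methoxyphenyl)butane-1,2-dione | COc1cccc(CCc2cc(OCc3ccccc3)c(OCc3ccccc3)c(C(=O)C(=O)CCc3cccc(OC)c3)c2)c1
F6 | step 10 | 4-{2,3-bis(benzyloxy)-5-[2-(3-methoxyphenyl)ethyl]phenyl}-5-[2-(3-methoxyphenyl)ethyl]cyclohexa-3,5-diene-1,2-dione | O=C1C=C(c2cc(CCc3cccc(OC)c3)cc(OCc3ccccc3)c2OCc2ccccc2)C(CCc2cccc(OC)c2)=CC1=O
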